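**Retrosynthetic overview**
- Target ⇐ spirocyclic cyclohexanone by equatorial methyl addition (sets the carbinol on the six-membered ring); that ketone ⇐ a secondary nitro compound (Nef).
- Spiro-cyclohexane ring (formed last) ⇐ mono-alkylated trione carrying a CH2NO2 group, by stitching one CH2 (formaldehyde) between the trione C–H and the nitro carbon; this sets the spiro centre.
- Mono-alkylated trione ⇐ 2-acetyl-4,4-diprenyl trione + cyclopentane carbaldehyde (reductive alkylation).
- Cyclopentane ring (formed first) ⇐ (E)-6-oxohept-2-enal + nitromethane by an organocatalytic asymmetric Michael/aldol domino; enal ⇐ hex-5-en-2-one + crotonaldehyde.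
- Trione ⇐ 2',4',6'-trihydroxyacetophenone + prenyl bromide (dearomatising bis-prenylation); ring order: trione ring (from the arene), cyclopentane, spiro-cyclohexane.

Assumption: triones are written in the enol tautomer of the target SMILES; in the mono-alkylated triones the ring carbon between the two ring carbonyls is configurationally labile and left undefined, and the nitro-bearing carbon of the spiro nitro compound is an epimer mixture that is erased in the Nef step.

**Step 1**
Reactants: 1 hex-5-en-2-one; 2 (E)-but-2-enal (crotonaldehyde)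
Product: 3 (E)-6-oxohept-2-enal
Conditions: 2 (5 equiv), second-generation Grubbs catalyst (2 mol %), CH2Cl2, 40 °C
Reagents that add atoms: none
Why: Olefin cross-metathesis: the terminal alkene of 1 and excess crotonaldehyde exchange alkylidene groups with loss of propene, and the conjugated product forms as the E isomer; no stereocentre is created.

**Step 2**
Reactants: 3 (E)-6-oxohept-2-enal; 4 nitromethane
Product: 6 (1S,2R,5R)-2-hydroxy-2-methyl-5-(nitromethyl)cyclopentane-1-carbaldehyde, via Michael adduct 5 (not isolated)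
Conditions: (S)-α,α-diphenylprolinol TMS ether (10 mol %), PhCO2H (10 mol %), 4 (3 equiv), MeOH, 0 °C to rt; then pyrrolidine (10 mol %), rt
Reagents that add atoms: none
Why: Iminium–enamine domino (Hayashi–Jørgensen Michael addition, then intramolecular 5-enolexo aldol): the silyl prolinol ether shields one face of the iminium ion so that nitromethane adds to the β-carbon and sets the first stereocentre (R in 5, not epimerisable), the resulting enamine adds to the methyl ketone, and the two centres made in the aldol step are reversible (enamine, retro-aldol) and settle under the amine in the most stable arrangement, CHO trans to CH2NO2 and cis to the hydrogen-bonded tertiary OH.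

**Step 3**
Reactants: 7 1-(2,4,6-trihydroxyphenyl)ethan-1-one; 8 1-bromo-3-methylbut-2-ene (prenyl bromide)
Product: 9 2-acetyl-3-hydroxy-4,4-bis(3-methylbut-2-en-1-yl)cyclohex-2-ene-1,5-dione
Conditions: NaOMe (3 equiv), 8 (2.1 equiv), MeOH, 0 °C to rt
Reagents that add atoms: none
Why: Base-mediated twofold C-prenylation of the phloroglucinolate: the second prenyl group enters at the already substituted ring carbon, which dearomatises the ring to the gem-diprenyl trione (lupulone-type alkylation); the aromatic 3,5-diprenyl isomer is removed by chromatography.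

**Step 4**
Reactants: 6 (1S,2R,5R)-2-hydroxy-2-methyl-5-(nitromethyl)cyclopentane-1-carbaldehyde; 9 2-acetyl-3-hydroxy-4,4-bis(3-methylbut-2-en-1-yl)cyclohex-2-ene-1,5-dione
Product: 11 2-acetyl-3-hydroxy-6-{[(1S,2R,5R)-2-hydroxy-2-methyl-5-(nitromethyl)cyclopentyl]methyl}-4,4-bis(3-methylbut-2-en-1-yl)cyclohex-2-ene-1,5-dione, via alkylidene trione 10 (not isolated)
Conditions: Hantzsch ester (1.1 equiv), L-proline (10 mol %), CH2Cl2, rt
Reagents that add atoms: none
Why: Three-component reductive alkylation (Knoevenagel condensation, then organocatalytic transfer hydrogenation): the only CH2 of 9 condenses with the aldehyde to alkylidene 10, which takes up hydride from the Hantzsch ester at once so that no bis-adduct forms; the aldehyde α-centre is already in its thermodynamic configuration and the other stereocentres are not involved.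

**Step 5**
Reactants: 11 2-acetyl-3-hydroxy-6-{[(1S,2R,5R)-2-hydroxy-2-methyl-5-(nitromethyl)cyclopentyl]methyl}-4,4-bis(3-methylbut-2-en-1-yl)cyclohex-2-ene-1,5-dione
Product: 14 (1S,3'R,3a'S,7a'R)-3-acetyl-3',4-dihydroxy-3'-methyl-5,5-bis(3-methylbut-2-en-1-yl)-7'-nitro-1',2',3',3a',4',6',7',7a'-octahydrospiro[cyclohex-3-ene-1,5'-indene]-2,6-dione, via nitro alcohol 12 (not isolated), via nitroalkene 13 (not isolated)
Conditions: aq. CH2O (1.2 equiv), Mg(OAc)2 (1.0 equiv), pyrrolidine (20 mol %), THF, 40 °C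
Reagents that add atoms: formaldehyde, C=O
Why: Proposed new method: formaldehyde-stitched spiroannulation – pyrrolidine and CH2O turn the CH2NO2 group into a 1-nitrovinyl group (Henry or nitro-Mannich addition, then elimination), and the magnesium enolate of the 2-alkyl-1,3-dione adds 6-endo to its CH2 terminus (Michael addition), which closes the ring and creates the spiro quaternary centre; Mg2+ sits in the chelating pocket of the acetyl oxygen and the adjacent ring oxygen, binds the nitro group and so holds that ring carbonyl gauche to the nitro carbon in a closed transition state, which should make it axial in the new chair (configuration S, as in the target), though this selectivity is a prediction; closest known chemistry: Knoevenagel-type nitroalkene formation from nitroalkanes and aldehydes, and Mg- or Ni-templated Michael addition of 2-substituted 1,3-dicarbonyls to nitroalkenes.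

**Step 6**
Reactants: 14 (1S,3'R,3a'S,7a'R)-3-acetyl-3',4-dihydroxy-3'-methyl-5,5-bis(3-methylbut-2-en-1-yl)-7'-nitro-1',2',3',3a',4',6',7',7a'-octahydrospiro[cyclohex-3-ene-1,5'-indene]-2,6-dione
Product: 15 (1S,3'R,3a'S,7a'R)-3-acetyl-3',4-dihydroxy-3'-methyl-5,5-bis(3-methylbut-2-en-1-yl)-2',3',3a',4',6',7a'-hexahydrospiro[cyclohex-3-ene-1,5'-indene]-2,6,7'(1'H)-trione
Conditions: NaOMe (2.2 equiv), MeOH, 0 °C; then aq. TiCl3 (4.5 equiv), NH4OAc buffer (pH 5), THF/H2O, 0 °C to rt
Reagents that add atoms: water, O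
Why: Nef reaction in the McMurry form: the nitronate is reduced by TiCl3 to the imine, which hydrolyses in the acetate buffer to the cyclohexanone without strong acid, so the prenyl groups and the tertiary alcohol survive; the ring-fusion centre next to the new ketone stays in the more stable trans-hydrindanone form.

**Step 7**
Reactants: 15 (1S,3'R,3a'S,7a'R)-3-acetyl-3',4-dihydroxy-3'-methyl-5,5-bis(3-methylbut-2-en-1-yl)-2',3',3a',4',6',7a'-hexahydrospiro[cyclohex-3-ene-1,5'-indene]-2,6,7'(1'H)-trione
Product: 16 (1S,3'R,3a'S,7'S,7a'R)-3-acetyl-3',4,7'-trihydroxy-3',7'-dimethyl-5,5-bis(3-methylbut-2-en-1-yl)-1',2',3',3a',4',6',7',7a'-octahydrospiro[cyclohex-3-ene-1,5'-indene]-2,6-dione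
Conditions: MeMgBr (6 equiv), CeCl3 (6 equiv), THF, −78 to −40 °C; aq. NH4Cl
Reagents that add atoms: methylmagnesium bromide, C[Mg]Br
Why: Imamoto organocerium 1,2-addition: the enolised triketone (present as its enolate) and the ketone flanked by two quaternary carbons do not react, and on the cyclohexanone the axial trione carbonyl on the spiro carbon (1,3 to the ketone) blocks axial attack, so methyl enters equatorially and the new tertiary OH is axial and syn to that carbonyl (S), as with 3,3-disubstituted cyclohexanones.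

**Compound list**
1 | hex-5-en-2-one | CC(=O)CCC=C | starting material
2 | (E)-but-2-enal | C/C=C/C=O | starting material
3 | (E)-6-oxohept-2-enal | CC(=O)CC/C=C/C=O | intermediate
4 | nitromethane | C[N+](=O)[O-] | starting material
5 | (3R)-3-(nitromethyl)-6-oxoheptanal (Michael adduct, present as its enamine) | O=CC[C@@H](CCC(C)=O)C[N+](=O)[O-] | intermediate
6 | (1S,2R,5R)-2-hydroxy-2-methyl-5-(nitromethyl)cyclopentane-1-carbaldehyde (CHO cis to OH, trans to CH2NO2) | O=C[C@H]1[C@@H](CC[C@@]1(C)O)C[N+](=O)[O-] | intermediate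
7 | 1-(2,4,6-trihydroxyphenyl)ethan-1-one | CC(=O)c1c(O)cc(O)cc1O | starting material
8 | 1-bromo-3-methylbut-2-ene | CC(C)=CCBr | starting material
9 | 2-acetyl-3-hydroxy-4,4-bis(3-methylbut-2-en-1-yl)cyclohex-2-ene-1,5-dione | CC(=O)C1=C(O)C(CC=C(C)C)(CC=C(C)C)C(=O)CC1=O | intermediate
10 | 2-acetyl-3-hydroxy-6-{[(1S,2R,5R)-2-hydroxy-2-methyl-5-(nitromethyl)cyclopentyl]methylidene}-4,4-bis(3-methylbut-2-en-1-yl)cyclohex-2-ene-1,5-dione | CC(=O)C1=C(O)C(CC=C(C)C)(CC=C(C)C)C(=O)C(=C[C@H]2[C@@H](CC[C@@]2(C)O)C[N+](=O)[O-])C1=O | intermediate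
11 | 2-acetyl-3-hydroxy-6-{[(1S,2R,5R)-2-hydroxy-2-methyl-5-(nitromethyl)cyclopentyl]methyl}-4,4-bis(3-methylbut-2-en-1-yl)cyclohex-2-ene-1,5-dione | CC(=O)C1=C(O)C(CC=C(C)C)(CC=C(C)C)C(=O)C(C[C@H]2[C@@H](CC[C@@]2(C)O)C[N+](=O)[O-])C1=O | intermediate
12 | 2-acetyl-3-hydroxy-6-{[(1S,2R,5R)-2-hydroxy-5-(2-hydroxy-1-nitroethyl)-2-methylcyclopentyl]methyl}-4,4-bis(3-methylbut-2-en-1-yl)cyclohex-2-ene-1,5-dione | CC(=O)C1=C(O)C(CC=C(C)C)(CC=C(C)C)C(=O)C(C[C@H]2[C@@H](CC[C@@]2(C)O)C(CO)[N+](=O)[O-])C1=O | intermediate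
13 | 2-acetyl-3-hydroxy-6-{[(1S,2R,5R)-2-hydroxy-2-methyl-5-(1-nitroethenyl)cyclopentyl]methyl}-4,4-bis(3-methylbut-2-en-1-yl)cyclohex-2-ene-1,5-dione | CC(=O)C1=C(O)C(CC=C(C)C)(CC=C(C)C)C(=O)C(C[C@H]2[C@@H](CC[C@@]2(C)O)C(=C)[N+](=O)[O-])C1=O | intermediate
14 | (1S,3'R,3a'S,7a'R)-3-acetyl-3',4-dihydroxy-3'-methyl-5,5-bis(3-methylbut-2-en-1-yl)-7'-nitro-1',2',3',3a',4',6',7',7a'-octahydrospiro[cyclohex-3-ene-1,5'-indene]-2,6-dione (trans-fused, 7'-epimer mixture) | CC(=O)C1=C(O)C(CC=C(C)C)(CC=C(C)C)C(=O)[C@@]2(C[C@H]3[C@@H](CC[C@@]3(C)O)C([N+](=O)[O-])C2)C1=O | intermediate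
15 | (1S,3'R,3a'S,7a'R)-3-acetyl-3',4-dihydroxy-3'-methyl-5,5-bis(3-methylbut-2-en-1-yl)-2',3',3a',4',6',7a'-hexahydrospiro[cyclohex-3-ene-1,5'-indene]-2,6,7'(1'H)-trione (trans-fused) | CC(=O)C1=C(O)C(CC=C(C)C)(CC=C(C)C)C(=O)[C@@]2(C[C@H]3[C@@H](CC[C@@]3(C)O)C(=O)C2)C1=O | intermediate
16 | (1S,3'R,3a'S,7'S,7a'R)-3-acetyl-3',4,7'-trihydroxy-3',7'-dimethyl-5,5-bis(3-methylbut-2-en-1-yl)-1',2',3',3a',4',6',7',7a'-octahydrospiro[cyclohex-3-ene-1,5'-indene]-2,6-dione (trans-fused; 7'-OH axial, syn to the C-2 carbonyl) | CC(=O)C1=C(O)C(CC=C(C)C)(CC=C(C)C)C(=O)[C@@]2(C[C@H]3[C@@H](CC[C@@]3(C)O)[C@@](C)(O)C2)C1=O | target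

**Step count**
Total: 7 steps. Longest linear sequence: 6 steps (steps 1, 2, 4, 5, 6, 7); step 3 is the convergent branch.

**Three steps most likely to fail**

Step 2 (domino Michael/aldol). The risks are closure through the nitronate instead of the enamine, loss of water to the cyclopentene carbaldehyde, and an unfavourable ratio at the two equilibrating centres. The fallback separates the two bond formations. It sets out from 3 and 4. Only the Michael addition is run under the same prolinol catalyst, and the aldehyde is trapped in the pot with HC(OMe)3 and TsOH as the acetal (5R)-7,7-dimethoxy-5-(nitromethyl)heptan-2-one F1. The acetal is then cleaved with aqueous AcOH and the ring is closed in a separate L-proline-mediated 5-enolexo aldol at low temperature. This comes back to the route at 6.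

Step 5 (the proposed new spiroannulation). The risks are double hydroxymethylation of the nitro carbon, polymerisation of the nitroalkene, and a poor ratio at the spiro centre. The fallback uses known reactions and forms the two bonds to the spiro carbon in the opposite order. It sets out from 6 and 9.
- NaBH4 in MeOH reduces the aldehyde of 6 to the diol (1R,2R,3R)-2-(hydroxymethyl)-1-methyl-3-(nitromethyl)cyclopentan-1-ol F2.
- TsCl in pyridine converts its primary OH into [(1R,2R,5R)-2-hydroxy-2-methyl-5-(nitromethyl)cyclopentyl]methyl 4-methylbenzenesulfonate F3.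
- Trione 9 and aqueous formaldehyde with catalytic piperidine give, by Knoevenagel condensation in the flask, 2-acetyl-3-hydroxy-6-methylidene-4,4-bis(3-methylbut-2-en-1-yl)cyclohex-2-ene-1,5-dione F4.
- The nitronate of F3 (Et3N) adds to F4 in a Michael reaction to give [(1R,2R,5R)-5-{2-[3-acetyl-4-hydroxy-5,5-bis(3-methylbut-2-en-1-yl)-2,6-dioxocyclohex-3-en-1-yl]-1-nitroethyl}-2-hydroxy-2-methylcyclopentyl]methyl 4-methylbenzenesulfonate F5.
- Cs2CO3 in DMF closes the ring by intramolecular C-alkylation of the 2-alkyl-1,3-dione with the primary tosylate (6-exo-tet).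

This comes back to the route at 14; the spiro epimers, if both form, are separated there.

Step 6 (Nef on a hindered secondary nitro group). The risks are slow nitronate formation next to the quaternary centre, retro-Michael opening, and over-reduction to the amine. The fallback sets out from 14 and goes through an isolable oxime. SnCl2, PhSH and Et3N reduce the nitro group to (1S,3'R,3a'S,7a'R)-3-acetyl-3',4-dihydroxy-7'-(hydroxyimino)-3'-methyl-5,5-bis(3-methylbut-2-en-1-yl)-1',2',3',3a',4',6',7',7a'-octahydrospiro[cyclohex-3-ene-1,5'-indene]-2,6-dione F6. The oxime is cleaved with aqueous NaHSO3 followed by dilute acid. This comes back to the route at 15.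

**Further compounds**
F1 | step 2 | (5R)-7,7-dimethoxy-5-(nitromethyl)heptan-2-one | COC(OC)C[C@@H](CCC(C)=O)C[N+](=O)[O-]
F2 | step 5 | (1R,2R,3R)-2-(hydroxymethyl)-1-methyl-3-(nitromethyl)cyclopentan-1-ol | OC[C@H]1[C@@H](CC[C@@]1(C)O)C[N+](=O)[O-]
F3 | step 5 | [(1R,2R,5R)-2-hydroxy-2-methyl-5-(nitromethyl)cyclopentyl]methyl 4-methylbenzenesulfonate | Cc1ccc(cc1)S(=O)(=O)OC[C@H]2[C@@H](CC[C@@]2(C)O)C[N+](=O)[O-]
F4 | step 5 | 2-acetyl-3-hydroxy-6-methylidene-4,4-bis(3-methylbut-2-en-1-yl)cyclohex-2-ene-1,5-dione | CC(=O)C1=C(O)C(CC=C(C)C)(CC=C(C)C)C(=O)C(=C)C1=O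
F5 | step 5 | [(1R,2R,5R)-5-{2-[3-acetyl-4-hydroxy-5,5-bis(3-methylbut-2-en-1-yl)-2,6-dioxocyclohex-3-en-1-yl]-1-nitroethyl}-2-hydroxy-2-methylcyclopentyl]methyl 4-methylbenzenesulfonate | CC(=O)C1=C(O)C(CC=C(C)C)(CC=C(C)C)C(=O)C(CC([N+](=O)[O-])[C@@H]2CC[C@@](C)(O)[C@H]2COS(=O)(=O)c3ccc(C)cc3)C1=O
F6 | step 6 | (1S,3'R,3a'S,7a'R)-3-acetyl-3',4-dihydroxy-7'-(hydroxyimino)-3'-methyl-5,5-bis(3-methylbut-2-en-1-yl)-1',2',3',3a',4',6',7',7a'-octahydrospiro[cyclohex-3-ene-1,5'-indene]-2,6-dione | CC(=O)C1=C(O)C(CC=C(C)C)(CC=C(C)C)C(=O)[C@@]2(C[C@H]3[C@@H](CC[C@@]3(C)O)C(=NO)C2)C1=O
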